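**Assumption:** the target is read as the (2R,3R,4R,5R,6E,8R; 2′S,3′S) isomer; locants C2–C8 refer to the nonenyl linker from ring A (the 2-ethylpyranone) to ring B (the central pyranone), and C2′/C3′ to the pentan-2-yl arm on ring B.

## Retrosynthetic overview

1. C5–O bond (last step): the target is the 1,3-transposed isomer of a C7-hydroxy-Δ5 triol; a suprafacial perrhenate shift relays C7 to C5 and creates the (6E)-alkene.
2. C7–C8 bond: anti-selective vinylogous aldol of the ring B silyl dienol ether with an (E)-2-methyl enal that already carries ring A.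
3. Enal: Wittig homologation of an aldehyde whose C2–C3 bond comes from the lateral aldol of the pyranone with an (S)-Roche-ester-derived aldehyde.
4. Ring B arm (C2′–C3′): asymmetric vinylogous aldol of the same pyranone with propanal.
5. Rings: both 4-pyranone rings come from one 2,6-diethyl-3,5-dimethyl-4-pyranone, made first by C–O cyclodehydration (3-pentanone + 2 propanoic acid); no ring is formed later.

## Route

Step 1
Reactants: 1 pentan-3-one; 2 propanoic acid (2.5 equiv)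
Product: 4 2,6-diethyl-3,5-dimethyl-4H-pyran-4-one, via triketone 3 (not isolated)
Conditions: polyphosphoric acid, 100 °C, 6 h
Reagents that add atoms: none
Why: Acid-mediated double C-acylation of the ketone gives the 1,3,5-triketone, whose enol oxygen closes onto the terminal carbonyl (C–O bond) and dehydrates to the 4-pyranone (polyphosphoric acid pyranone synthesis); no stereocentre is formed.

Step 2
Reactants: 4 2,6-diethyl-3,5-dimethyl-4H-pyran-4-one (1.05 equiv); 5 propanal (1.5 equiv)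
Product: 8 6-[(2S,3S)-3-{[tert-butyl(dimethyl)silyl]oxy}pentan-2-yl]-2-ethyl-3,5-dimethyl-4H-pyran-4-one, via potassium dienolate 6 (not isolated), via silyl dienol ether 7 (not isolated)
Conditions: KN(SiMe3)2 (1.00 equiv), THF, −78 °C; tBuMe2SiOTf (1.00 equiv), −78 °C; evaporate, pentane, filter; EtCHO, (R)-3,3′-bis[3,5-bis(trifluoromethyl)phenyl]-1,1′-binaphthalene-2,2′-disulfonimide (2 mol%), toluene, −78 → −40 °C
Reagents that add atoms: tert-butyldimethylsilyl trifluoromethanesulfonate, CC(C)(C)[Si](C)(C)OS(=O)(=O)C(F)(F)F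
Why: Proposed new method: the dissociated potassium dienolate is silylated at oxygen and leaves only pentane-insoluble KOTf, so no Lewis-acidic lithium salt or free silyl triflate reaches the catalytic stage; the disulfonimide is silylated by a trace of 7 and the resulting silylium-type Lewis acid activates propanal as an ion pair with the chiral anion; the exocyclic carbon of 7 attacks the Re face through an open antiperiplanar transition state (anti, by analogy with vinylogous Mukaiyama aldols of γ-methyl dienol ethers), the aldehyde oxygen keeps its silyl group and the aromatic 4-silyloxypyrylium formed on C–C bond formation returns its silyl group to the catalyst, so C2′ and C3′ are set as (2S,3S); closest known reaction: disulfonimide-catalysed Mukaiyama and vinylogous Mukaiyama aldol additions of silyl ketene acetals, not yet shown for 2-alkylidene-4-silyloxy-2H-pyrans (the catalyst antipode is used if the observed sense is opposite).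

Step 3
Reactants: 9 methyl (2S)-3-hydroxy-2-methylpropanoate
Product: 10 methyl (2S)-2-methyl-3-[(triethylsilyl)oxy]propanoate
Conditions: Et3SiCl, imidazole, CH2Cl2, 0 °C → rt
Reagents that add atoms: chlorotriethylsilane, CC[Si](CC)(CC)Cl
Why: Standard silyl ether formation on the primary alcohol; the stereocentre is not touched.

Step 4
Reactants: 10 methyl (2S)-2-methyl-3-[(triethylsilyl)oxy]propanoate
Product: 11 (2S)-2-methyl-3-[(triethylsilyl)oxy]propanal
Conditions: iBu2AlH (1.1 equiv), CH2Cl2, −78 °C; aq. KNaC4H4O6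
Reagents that add atoms: none
Why: Low-temperature half-reduction of the ester through a stable tetrahedral aluminium hemiacetal (DIBAL reduction) gives the aldehyde without epimerising the α-centre.

Step 5
Reactants: 4 2,6-diethyl-3,5-dimethyl-4H-pyran-4-one (1.3 equiv); 11 (2S)-2-methyl-3-[(triethylsilyl)oxy]propanal
Product: 13 2-ethyl-6-[(2R,3R,4S)-3-hydroxy-4-methyl-5-[(triethylsilyl)oxy]pentan-2-yl]-3,5-dimethyl-4H-pyran-4-one, via lithium dienolate 12 (not isolated)
Conditions: LiN(SiMe3)2 (1.0 equiv rel. to 4), THF, −78 °C; 11, −78 °C, 1 h; aq. NH4Cl; chromatography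
Reagents that add atoms: none
Why: Known lateral (vinylogous) aldol of the lithium dienolate of this pyranone, where lithium is kept because the alkoxide-forming addition needs the metal on the aldehyde oxygen; Felkin–Anh attack on the α-methyl aldehyde fixes C3 relative to C4 (3,4-syn), whereas C2/C3 selectivity is expected to be only modest, so the (2R,3R,4S) isomer is separated from its C2 epimer by chromatography.

Step 6
Reactants: 13 2-ethyl-6-[(2R,3R,4S)-3-hydroxy-4-methyl-5-[(triethylsilyl)oxy]pentan-2-yl]-3,5-dimethyl-4H-pyran-4-one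
Product: 14 6-[(2R,3R,4S)-3-{[tert-butyl(dimethyl)silyl]oxy}-4-methyl-5-[(triethylsilyl)oxy]pentan-2-yl]-2-ethyl-3,5-dimethyl-4H-pyran-4-one
Conditions: tBuMe2SiOTf, 2,6-lutidine, CH2Cl2, −78 → 0 °C
Reagents that add atoms: tert-butyldimethylsilyl trifluoromethanesulfonate, CC(C)(C)[Si](C)(C)OS(=O)(=O)C(F)(F)F
Why: Silyl triflate silylation of the hindered secondary alcohol protects C3–OH and blocks retro-aldol cleavage in the following steps.

Step 7
Reactants: 14 6-[(2R,3R,4S)-3-{[tert-butyl(dimethyl)silyl]oxy}-4-methyl-5-[(triethylsilyl)oxy]pentan-2-yl]-2-ethyl-3,5-dimethyl-4H-pyran-4-one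
Product: 15 (2R,3S,4R)-3-{[tert-butyl(dimethyl)silyl]oxy}-4-(6-ethyl-3,5-dimethyl-4-oxo-4H-pyran-2-yl)-2-methylpentanal
Conditions: (COCl)2 (4 equiv), DMSO (8 equiv), CH2Cl2, −78 → −35 °C; Et3N, → 0 °C
Reagents that add atoms: none
Why: Under Swern conditions a primary triethylsilyl ether is cleaved and oxidised directly to the aldehyde while the secondary tert-butyldimethylsilyl ether survives (Swern oxidation of a silyl ether); the cold conditions keep the α-centre intact.

Step 8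
Reactants: 15 (2R,3S,4R)-3-{[tert-butyl(dimethyl)silyl]oxy}-4-(6-ethyl-3,5-dimethyl-4-oxo-4H-pyran-2-yl)-2-methylpentanal; 16 2-(triphenylphosphoranylidene)propanal (1.3 equiv)
Product: 17 (2E,4S,5R,6R)-5-{[tert-butyl(dimethyl)silyl]oxy}-6-(6-ethyl-3,5-dimethyl-4-oxo-4H-pyran-2-yl)-2,4-dimethylhept-2-enal
Conditions: toluene, 90 °C, 12 h
Reagents that add atoms: none
Why: Stabilised-ylide olefination (Wittig reaction) gives the (E)-2-methyl enal with the formyl group trans to C4, the geometry needed for the later chair-like oxygen shift.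

Step 9
Reactants: 8 6-[(2S,3S)-3-{[tert-butyl(dimethyl)silyl]oxy}pentan-2-yl]-2-ethyl-3,5-dimethyl-4H-pyran-4-one (1.3 equiv); 17 (2E,4S,5R,6R)-5-{[tert-butyl(dimethyl)silyl]oxy}-6-(6-ethyl-3,5-dimethyl-4-oxo-4H-pyran-2-yl)-2,4-dimethylhept-2-enal
Product: 20 6-[(2R,3R,4S,5E,7S,8R)-3,7-bis{[tert-butyl(dimethyl)silyl]oxy}-8-{6-[(2S,3S)-3-{[tert-butyl(dimethyl)silyl]oxy}pentan-2-yl]-3,5-dimethyl-4-oxo-4H-pyran-2-yl}-4,6-dimethylnon-5-en-2-yl]-2-ethyl-3,5-dimethyl-4H-pyran-4-one, via potassium dienolate 18 (not isolated), via silyl dienol ether 19 (not isolated)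
Conditions: 8, KN(SiMe3)2 (0.95 equiv rel. to 8), THF, −78 °C; tBuMe2SiOTf (0.95 equiv rel. to 8), −78 °C; evaporate, pentane, filter; 17, (S)-3,3′-bis[3,5-bis(trifluoromethyl)phenyl]-1,1′-binaphthalene-2,2′-disulfonimide (5 mol%), toluene, −78 → −40 °C
Reagents that add atoms: tert-butyldimethylsilyl trifluoromethanesulfonate, CC(C)(C)[Si](C)(C)OS(=O)(=O)C(F)(F)F
Why: Proposed new method: the same silylium/chiral-counteranion vinylogous Mukaiyama aldol as in step 2, now with the antipodal disulfonimide, so that the less hindered ethylidene carbon of 19 (kinetic deprotonation of the CH2 rather than the tertiary C2′–H) adds 1,2 to the Si face of the enal carbonyl through the open anti transition state and sets C7 and C8 as (7S,8R) under catalyst control; closest known reaction: disulfonimide-catalysed vinylogous Mukaiyama aldol additions to α,β-unsaturated aldehydes.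

Step 10
Reactants: 20 6-[(2R,3R,4S,5E,7S,8R)-3,7-bis{[tert-butyl(dimethyl)silyl]oxy}-8-{6-[(2S,3S)-3-{[tert-butyl(dimethyl)silyl]oxy}pentan-2-yl]-3,5-dimethyl-4-oxo-4H-pyran-2-yl}-4,6-dimethylnon-5-en-2-yl]-2-ethyl-3,5-dimethyl-4H-pyran-4-one
Product: 21 6-[(2R,3R,4S,5E,7S,8R)-3,7-dihydroxy-8-{6-[(2S,3S)-3-hydroxypentan-2-yl]-3,5-dimethyl-4-oxo-4H-pyran-2-yl}-4,6-dimethylnon-5-en-2-yl]-2-ethyl-3,5-dimethyl-4H-pyran-4-one
Conditions: HF·pyridine, pyridine, THF, 0 °C → rt
Reagents that add atoms: none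
Why: Fluoride cleavage of the three silyl ethers under buffered, non-basic conditions (desilylation) avoids retro-aldol and allylic ionisation; no stereocentre is affected.

Step 11
Reactants: 21 6-[(2R,3R,4S,5E,7S,8R)-3,7-dihydroxy-8-{6-[(2S,3S)-3-hydroxypentan-2-yl]-3,5-dimethyl-4-oxo-4H-pyran-2-yl}-4,6-dimethylnon-5-en-2-yl]-2-ethyl-3,5-dimethyl-4H-pyran-4-one
Product: 23 2-ethyl-6-[(2R,3R,4R,5R,6E,8R)-3,5-dihydroxy-8-{6-[(2S,3S)-3-hydroxypentan-2-yl]-3,5-dimethyl-4-oxo-4H-pyran-2-yl}-4,6-dimethylnon-6-en-2-yl]-3,5-dimethyl-4H-pyran-4-one, via phenylboronate 22 (not isolated)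
Conditions: Ph3SiOReO3 (5 mol%), PhB(OH)2 (1.1 equiv), 4 Å molecular sieves, Et2O, −50 → −30 °C; Et3N; pinacol, rt
Reagents that add atoms: none
Why: Proposed new method: the perrhenate ester (heptavalent rhenium) of the C7 allylic alcohol undergoes a chair-like suprafacial [3,3] shift with the C8 substituent equatorial, which moves oxygen to C5 with (7S)→(5R) chirality transfer and forms the (6E)-alkene; the otherwise thermoneutral equilibrium is pulled to one side because only the product has a 1,3-diol (C3–OH/C5–OH) that condenses with PhB(OH)2 to a six-membered boronate, whose planar O–B–O unit tolerates the anti-diol and shields the new allylic oxygen from further perrhenate exchange before pinacol releases 23; closest known reaction: triphenylsilyl perrhenate-catalysed 1,3-transposition of allylic alcohols with acetal capture by a neighbouring hydroxyl.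

## Compound list

1 | pentan-3-one | CCC(=O)CC | starting material
2 | propanoic acid | CCC(=O)O | starting material
3 | 4,6-dimethylnonane-3,5,7-trione (stereo- and enol-isomer mixture) | CCC(=O)C(C)C(=O)C(C)C(=O)CC | intermediate (not isolated)
4 | 2,6-diethyl-3,5-dimethyl-4H-pyran-4-one | CCc1oc(CC)c(C)c(=O)c1C | intermediate
5 | propanal | CCC=O | starting material
6 | potassium (2Z)-6-ethyl-2-ethylidene-3,5-dimethyl-2H-pyran-4-olate | C/C=C1\OC(CC)=C(C)C([O-])=C1C.[K+] | intermediate (not isolated)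
7 | tert-butyl{[(2Z)-6-ethyl-2-ethylidene-3,5-dimethyl-2H-pyran-4-yl]oxy}dimethylsilane | C/C=C1\OC(CC)=C(C)C(O[Si](C)(C)C(C)(C)C)=C1C | intermediate (not isolated)
8 | 6-[(2S,3S)-3-{[tert-butyl(dimethyl)silyl]oxy}pentan-2-yl]-2-ethyl-3,5-dimethyl-4H-pyran-4-one | CCc1oc([C@@H](C)[C@@H](O[Si](C)(C)C(C)(C)C)CC)c(C)c(=O)c1C | intermediate
9 | methyl (2S)-3-hydroxy-2-methylpropanoate | COC(=O)[C@@H](C)CO | starting material
10 | methyl (2S)-2-methyl-3-[(triethylsilyl)oxy]propanoate | COC(=O)[C@@H](C)CO[Si](CC)(CC)CC | intermediate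
11 | (2S)-2-methyl-3-[(triethylsilyl)oxy]propanal | O=C[C@@H](C)CO[Si](CC)(CC)CC | intermediate
12 | lithium (2Z)-6-ethyl-2-ethylidene-3,5-dimethyl-2H-pyran-4-olate | C/C=C1\OC(CC)=C(C)C([O-])=C1C.[Li+] | intermediate (not isolated)
13 | 2-ethyl-6-[(2R,3R,4S)-3-hydroxy-4-methyl-5-[(triethylsilyl)oxy]pentan-2-yl]-3,5-dimethyl-4H-pyran-4-one | CCc1oc([C@H](C)[C@H](O)[C@@H](C)CO[Si](CC)(CC)CC)c(C)c(=O)c1C | intermediate
14 | 6-[(2R,3R,4S)-3-{[tert-butyl(dimethyl)silyl]oxy}-4-methyl-5-[(triethylsilyl)oxy]pentan-2-yl]-2-ethyl-3,5-dimethyl-4H-pyran-4-one | CCc1oc([C@H](C)[C@H](O[Si](C)(C)C(C)(C)C)[C@@H](C)CO[Si](CC)(CC)CC)c(C)c(=O)c1C | intermediate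
15 | (2R,3S,4R)-3-{[tert-butyl(dimethyl)silyl]oxy}-4-(6-ethyl-3,5-dimethyl-4-oxo-4H-pyran-2-yl)-2-methylpentanal | CCc1oc([C@H](C)[C@H](O[Si](C)(C)C(C)(C)C)[C@@H](C)C=O)c(C)c(=O)c1C | intermediate
16 | 2-(triphenylphosphoranylidene)propanal | CC(C=O)=P(c1ccccc1)(c1ccccc1)c1ccccc1 | starting material
17 | (2E,4S,5R,6R)-5-{[tert-butyl(dimethyl)silyl]oxy}-6-(6-ethyl-3,5-dimethyl-4-oxo-4H-pyran-2-yl)-2,4-dimethylhept-2-enal | CCc1oc([C@H](C)[C@H](O[Si](C)(C)C(C)(C)C)[C@@H](C)/C=C(C)/C=O)c(C)c(=O)c1C | intermediate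
18 | potassium (2Z)-6-[(2S,3S)-3-{[tert-butyl(dimethyl)silyl]oxy}pentan-2-yl]-2-ethylidene-3,5-dimethyl-2H-pyran-4-olate | C/C=C1\OC([C@@H](C)[C@@H](O[Si](C)(C)C(C)(C)C)CC)=C(C)C([O-])=C1C.[K+] | intermediate (not isolated)
19 | tert-butyl{[(2Z)-6-[(2S,3S)-3-{[tert-butyl(dimethyl)silyl]oxy}pentan-2-yl]-2-ethylidene-3,5-dimethyl-2H-pyran-4-yl]oxy}dimethylsilane | C/C=C1\OC([C@@H](C)[C@@H](O[Si](C)(C)C(C)(C)C)CC)=C(C)C(O[Si](C)(C)C(C)(C)C)=C1C | intermediate (not isolated)
20 | 6-[(2R,3R,4S,5E,7S,8R)-3,7-bis{[tert-butyl(dimethyl)silyl]oxy}-8-{6-[(2S,3S)-3-{[tert-butyl(dimethyl)silyl]oxy}pentan-2-yl]-3,5-dimethyl-4-oxo-4H-pyran-2-yl}-4,6-dimethylnon-5-en-2-yl]-2-ethyl-3,5-dimethyl-4H-pyran-4-one | CCc1oc([C@H](C)[C@H](O[Si](C)(C)C(C)(C)C)[C@@H](C)/C=C(C)/[C@@H](O[Si](C)(C)C(C)(C)C)[C@@H](C)c2oc([C@@H](C)[C@@H](O[Si](C)(C)C(C)(C)C)CC)c(C)c(=O)c2C)c(C)c(=O)c1C | intermediate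
21 | 6-[(2R,3R,4S,5E,7S,8R)-3,7-dihydroxy-8-{6-[(2S,3S)-3-hydroxypentan-2-yl]-3,5-dimethyl-4-oxo-4H-pyran-2-yl}-4,6-dimethylnon-5-en-2-yl]-2-ethyl-3,5-dimethyl-4H-pyran-4-one | CCc1oc([C@H](C)[C@H](O)[C@@H](C)/C=C(C)/[C@@H](O)[C@@H](C)c2oc([C@@H](C)[C@@H](O)CC)c(C)c(=O)c2C)c(C)c(=O)c1C | intermediate
22 | cyclic phenylboronate of 23 (2-phenyl-1,3,2-dioxaborinane spanning O3 and O5; stereocentres as in 23) | CCc1oc([C@H](C)[C@H](O3)[C@@H](C)[C@@H](OB3c4ccccc4)/C(C)=C/[C@@H](C)c2oc([C@@H](C)[C@@H](O)CC)c(C)c(=O)c2C)c(C)c(=O)c1C | intermediate (not isolated)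
23 | 2-ethyl-6-[(2R,3R,4R,5R,6E,8R)-3,5-dihydroxy-8-{6-[(2S,3S)-3-hydroxypentan-2-yl]-3,5-dimethyl-4-oxo-4H-pyran-2-yl}-4,6-dimethylnon-6-en-2-yl]-3,5-dimethyl-4H-pyran-4-one | CCc1oc([C@H](C)[C@H](O)[C@@H](C)[C@@H](O)/C(C)=C/[C@@H](C)c2oc([C@@H](C)[C@@H](O)CC)c(C)c(=O)c2C)c(C)c(=O)c1C | target

Descriptor changes along the route (for example 4S in 13, 14, 20 and 21 but 4R in 23, or 3R in 13 but 3S in 15) come from changes in CIP priority only; no centre is inverted after it is set.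

## Step count and risk

Total step count: 11.
Longest linear sequence: 9 steps (from 9 to 23, steps 3 to 11).

Steps most likely to fail:

**Step 2 (new asymmetric vinylogous aldol).** Risks are slow turnover because the pyranone carbonyl binds the silyl cation, and uncertain anti and enantioselectivity. The fallback sets out from 4 and comes back at 8. Deprotonation of 4 with LiN(SiMe3)2 in THF at −78 °C gives lithium dienolate 12, the intermediate of step 5, and addition of propanal 5 (the known lateral aldol of this pyranone) gives the syn and anti alcohols as racemates. The racemic anti alcohol rac-2-ethyl-6-[(2S*,3S*)-3-hydroxypentan-2-yl]-3,5-dimethyl-4H-pyran-4-one F1 is separated by chromatography. It is resolved by lipase-catalysed acylation (Candida antarctica lipase B, vinyl acetate, tert-butyl methyl ether, 35 °C); by the Kazlauskas rule this acetylates the (3R)-carbinol to (2R,3R)-2-(6-ethyl-3,5-dimethyl-4-oxo-4H-pyran-2-yl)pentan-3-yl acetate F2. It leaves 2-ethyl-6-[(2S,3S)-3-hydroxypentan-2-yl]-3,5-dimethyl-4H-pyran-4-one F3, which is silylated (tBuMe2SiOTf, 2,6-lutidine) to 8.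

**Step 9 (new asymmetric vinylogous aldol on the enal).** Risks are proton or silyl scrambling between the two pyranone rings and incomplete catalyst control. The fallback sets out from 8 and 17 and comes back at 21. Compound 8 is deprotonated with LiN(SiMe3)2 (THF, −78 °C) to lithium (2Z)-6-[(2S,3S)-3-{[tert-butyl(dimethyl)silyl]oxy}pentan-2-yl]-2-ethylidene-3,5-dimethyl-2H-pyran-4-olate F4, which is added directly to enal 17 and quenched with aq. NH4Cl. This is the known lithium dienolate aldol without catalyst control. The C7/C8 diastereomers are separated by preparative HPLC. The (7S,8R)-alcohol 6-[(2R,3R,4S,5E,7S,8R)-3-{[tert-butyl(dimethyl)silyl]oxy}-8-{6-[(2S,3S)-3-{[tert-butyl(dimethyl)silyl]oxy}pentan-2-yl]-3,5-dimethyl-4-oxo-4H-pyran-2-yl}-7-hydroxy-4,6-dimethylnon-5-en-2-yl]-2-ethyl-3,5-dimethyl-4H-pyran-4-one F5 is desilylated with HF·pyridine to 21.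

**Step 11 (new boronate-driven transposition).** Risks are ionisation of the allylic perrhenate, which erodes the C7→C5 chirality transfer or leads to cyclisation onto C3–OH, and catalyst binding by the pyranones. The fallback sets out from 21 and comes back at 23; it gives up the chirality relay. Re2O7 (5 mol%) with 2,2-dimethoxypropane in CH2Cl2 at room temperature, the established transposition with thermodynamic acetal capture, converts 21 into the all-cis acetonide of the C5 epimer, the 3,5-O-isopropylidene acetal of (5S)-23 F6. Aqueous acetic acid frees 2-ethyl-6-[(2R,3R,4R,5S,6E,8R)-3,5-dihydroxy-8-{6-[(2S,3S)-3-hydroxypentan-2-yl]-3,5-dimethyl-4-oxo-4H-pyran-2-yl}-4,6-dimethylnon-6-en-2-yl]-3,5-dimethyl-4H-pyran-4-one F7. MnO2 oxidises only the allylic C5 alcohol to 2-ethyl-6-[(2R,3S,4R,6E,8R)-3-hydroxy-8-{6-[(2S,3S)-3-hydroxypentan-2-yl]-3,5-dimethyl-4-oxo-4H-pyran-2-yl}-4,6-dimethyl-5-oxonon-6-en-2-yl]-3,5-dimethyl-4H-pyran-4-one F8. Hydroxyl-directed reduction with Me4NBH(OAc)3 (acetic acid/acetonitrile, −30 °C, Evans–Saksena 1,3-anti reduction) then gives 23. Any (5R) material from the first operation converges at the same enone.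

## Further compounds

F1 | step 2 | rac-2-ethyl-6-[(2S*,3S*)-3-hydroxypentan-2-yl]-3,5-dimethyl-4H-pyran-4-one (racemic anti alcohol) | CCc1oc([C@@H](C)[C@@H](O)CC)c(C)c(=O)c1C.CCc1oc([C@H](C)[C@H](O)CC)c(C)c(=O)c1C
F2 | step 2 | (2R,3R)-2-(6-ethyl-3,5-dimethyl-4-oxo-4H-pyran-2-yl)pentan-3-yl acetate | CCc1oc([C@H](C)[C@H](OC(C)=O)CC)c(C)c(=O)c1C
F3 | step 2 | 2-ethyl-6-[(2S,3S)-3-hydroxypentan-2-yl]-3,5-dimethyl-4H-pyran-4-one | CCc1oc([C@@H](C)[C@@H](O)CC)c(C)c(=O)c1C
F4 | step 9 | lithium (2Z)-6-[(2S,3S)-3-{[tert-butyl(dimethyl)silyl]oxy}pentan-2-yl]-2-ethylidene-3,5-dimethyl-2H-pyran-4-olate | C/C=C1\OC([C@@H](C)[C@@H](O[Si](C)(C)C(C)(C)C)CC)=C(C)C([O-])=C1C.[Li+]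
F5 | step 9 | 6-[(2R,3R,4S,5E,7S,8R)-3-{[tert-butyl(dimethyl)silyl]oxy}-8-{6-[(2S,3S)-3-{[tert-butyl(dimethyl)silyl]oxy}pentan-2-yl]-3,5-dimethyl-4-oxo-4H-pyran-2-yl}-7-hydroxy-4,6-dimethylnon-5-en-2-yl]-2-ethyl-3,5-dimethyl-4H-pyran-4-one | CCc1oc([C@H](C)[C@H](O[Si](C)(C)C(C)(C)C)[C@@H](C)/C=C(C)/[C@@H](O)[C@@H](C)c2oc([C@@H](C)[C@@H](O[Si](C)(C)C(C)(C)C)CC)c(C)c(=O)c2C)c(C)c(=O)c1C
F6 | step 11 | 3,5-O-isopropylidene acetal of (5S)-23 (2,2-dimethyl-1,3-dioxane spanning O3 and O5; linker 2R,3R,4R,5S,6E,8R) | CCc1oc([C@H](C)[C@H](O3)[C@@H](C)[C@H](OC3(C)C)/C(C)=C/[C@@H](C)c2oc([C@@H](C)[C@@H](O)CC)c(C)c(=O)c2C)c(C)c(=O)c1C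
F7 | step 11 | 2-ethyl-6-[(2R,3R,4R,5S,6E,8R)-3,5-dihydroxy-8-{6-[(2S,3S)-3-hydroxypentan-2-yl]-3,5-dimethyl-4-oxo-4H-pyran-2-yl}-4,6-dimethylnon-6-en-2-yl]-3,5-dimethyl-4H-pyran-4-one | CCc1oc([C@H](C)[C@H](O)[C@@H](C)[C@H](O)/C(C)=C/[C@@H](C)c2oc([C@@H](C)[C@@H](O)CC)c(C)c(=O)c2C)c(C)c(=O)c1C
F8 | step 11 | 2-ethyl-6-[(2R,3S,4R,6E,8R)-3-hydroxy-8-{6-[(2S,3S)-3-hydroxypentan-2-yl]-3,5-dimethyl-4-oxo-4H-pyran-2-yl}-4,6-dimethyl-5-oxonon-6-en-2-yl]-3,5-dimethyl-4H-pyran-4-one | CCc1oc([C@H](C)[C@H](O)[C@@H](C)C(=O)/C(C)=C/[C@@H](C)c2oc([C@@H](C)[C@@H](O)CC)c(C)c(=O)c2C)c(C)c(=O)c1C
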